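## The problem

The target (29, CNP0169875.1) is (13S)-3β,7α-diacetoxylabd-8(17)-en-15-oic acid (3S,5R,7R,9R,10S,13S); labdane numbering is used throughout. It is a trans-fused decalin (rings A and B) with a gem-dimethyl group at C4, an angular methyl (C20) on the quaternary C10, an exocyclic methylene (C17) at C8 and a five-carbon acid chain on C9. Five stereocentres sit on the bicycle and depend on one another. Once C10 is fixed, the axial 10β-methyl (with the 4β-methyl) should send hydrogen to the α face of C5, hydride to the α face of C3 (equatorial 3β-oxygen) and oxygen to the α face of C7 (axial), while C9 is epimerisable next to a C8 carbonyl and should settle equatorial. C13 is four bonds from the ring and cannot be controlled by it, so it has to arrive enantiopure in a side-chain fragment with differentiated ends. The hard positions are the quaternary C10, the C9–C11 bond (C9 is the more hindered α-carbon of any C8 ketone) and the axial allylic oxygen at C7. The 7α-acetate is allylic and axial beside the 1,1-disubstituted alkene, so acid threatens ionisation or migration of the double bond; the alkene forbids late hydrogenation. Two acetates beside a free acid exclude any late ester hydrolysis, so the acid must be free before acetylation. The enabling feature is that ring A with its C3 oxygen, the C5–C10 bond and ring B with an oxygen at C8 are the skeleton of 6-methoxy-2-tetralone (1). After Birch reduction C5 and C10 form a tetrasubstituted alkene homoallylic to the C3 oxygen, so C20 can be added as CH2 across C5=C10 from the face of a C3 hydroxyl and later released as the 10β-methyl.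

## Retrosynthesis

**29 to 28.** The two O–acetyl bonds at O3 and O7 are cut first. With the acid already free in diol acid 28, acetylation is the only operation left, and no ester has to be hydrolysed beside the acetates; carrying a C15 ester to the end would demand exactly that. The forward step must acylate an axial allylic alcohol without acid.

**28 to 27.** The C7–O bond is cut, leaving the 8(17)-ene 27. The alternative of oxygenating C7 at the ketone stage and methylenating afterwards would expose an axial α-ketol to a basic ylide. Allylic oxidation uses the alkene itself as the handle; it must choose the ring CH2 (C7) over the tertiary C9–H and deliver oxygen axially.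

**27 to 26.** The C8=C17 bond is cut to the 17-nor ketone 26. This removes the acid-sensitive alkene and makes C9 an epimerisable centre that can be set under thermodynamic control. The forward Wittig reaction must work on a ketone flanked by a tertiary carbon in the presence of carboxylate and alkoxide.

**26 to 17 and 23.** The C9–C11 bond is cut. This cut, and not one further out in the chain, uses the native C8 carbonyl as the activating group and lets C13 arrive intact in the five-carbon iodo ester 23. The C8 ketone enolises towards C7, so C7 is first occupied by a hydroxymethylene group (17). The dianion can then form only at C9, and the blocking carbon is later lost as formate in the same basic treatment that frees the acid and equilibrates C9. The forward reaction must alkylate a carbanion next to the quaternary C10.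

**23 to 21, 19 and 18.** The side chain has the hidden mirror plane of 3-methylglutarate. Diester 18 is desymmetrised enzymatically to half-ester 19; reduction of the ester end gives lactone 21; iodide opens the lactone at the O–CH2 bond to give 23. No C–C bond is made and the stereocentre is never at risk.

**17 to 16, 14, 13 and 12.** The C7–CHO bond, the C3 carbinol hydrogen, the C5 hydrogen and the two C4–CH3 bonds are removed in turn. This leads from hydroxymethylene ketone 17 through hydroxy ketone 16, saturated ketone 14 and 4,4-dimethyl enone 13 to enone ketal 12. Each forward step is a standard operation on a 10-methyl octalone and each new centre (C5, C3) is controlled by the axial methyl groups.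

**12 to 11 and 9.** The C5–C20 bond is re-formed in the retrosynthetic sense: enedione 11 (and its C8 ketal 12) comes from the cyclopropyl ketone 9 by acid isomerisation. The free cyclopropyl dione 10 is C2-symmetric, so loss of the ketal during this step cannot create a regiochemical problem. The forward step must break only the ring-fusion–C20 bond.

**9 to 8, then 5 and 6.** The key disconnection cuts C5–C20 and C10–C20. Cyclopropyl alcohol 8 comes from homoallylic alcohol 5 and diiodomethane (6). Installing C20 this way, and not by conjugate addition or angular alkylation, turns the problem of a quaternary centre into the facial delivery of CH2 to a symmetrical alkene by a neighbouring hydroxyl. Precursor 5 has a single stereocentre.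

**5 to 4, 3, 2 and 1.** The C3 carbinol is set by enzymatic reduction of the achiral β,γ-enone 4. Enone 4 comes from dienol ether 3, the Birch product of ketal 2, which is made from commercial 1. All carbons of the bicycle except C20, C18, C19 and C17 are bought in one piece.

## Roads not taken

**Alternative 1:** Cut C1–C10. In the forward sense the phenoxide of the dibromophenol mesylate A2 would attack its tethered C1 mesylate through the methyl-bearing para carbon (KOt-Bu), closing ring A and giving the cross-conjugated dibromodienone A1 with C10 quaternary.
- Merits: the side chain with C13 is already on the arene, so the hindered C9 alkylation of the chosen plan is avoided, and a C7 carbonyl is in place. In these two respects this road is better.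
- Weak points: C10 is formed under the influence of a C3 stereocentre reached only through a flexible tether bearing a gem-dimethyl group. O-alkylation competes. A1 still requires stereocontrolled reduction of two fully substituted alkenes (setting C5 and C9), removal of two bromines and introduction of the missing C17 at C8.
- Comparison: the chosen plan sets against the convergence of A1 a reliable relay of configuration from one carbinol to C10, and then to C5, C3, C9 and C7 on saturated intermediates.

**Alternative 2:** Cut C5–C10 and C8–C9. The triene A4, an (E)-3-methyl enal tethered to an (E,E)-1-silyloxy diene, would undergo intramolecular Diels–Alder reaction on heating or with Me2AlCl to give the trans-fused aldehyde A3.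
- Merits: both rings and four contiguous stereocentres (C5, C10, C9, C8) would be made in one step, and the C11 formyl group on C9 is an ideal handle for the side chain. For the C9 substituent this road is clearly better than the chosen one.
- Weak points: the dienophile is β,β-disubstituted and must form the quaternary centre. Decatrienes with a four-atom tether are known for modest cis/trans selectivity. The silyloxy diene is sensitive to the Lewis acid that the sluggish dienophile calls for. A4 needs a long linear synthesis with three defined alkenes. After the cycloaddition the C8 oxygen must be turned into the methylene and the C6=C7 alkene into a C7 oxygen with loss of unsaturation.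
- Comparison: the chosen plan is longer in ring elaboration, but its ring fusion and absolute configuration rest on precedented substrate control and the bicycle is bought.

**Alternative 3:** Cut C7–C8 and C9–C10. The vinylcyclohexene A6 (with the C3 silyl ether) would add ethyl buta-2,3-dienoate A7 through its conjugated double bond (heat or EtAlCl2) to give the diene ester A5.
- Merits: ring B, the exocyclic methylene, the C11 carbon and the quaternary C10 would appear in one intermolecular step. On step count to the bicyclic core and on direct installation of C17 this road is better.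
- Weak points: A6 is a 2,6,6-trisubstituted 1-vinylcyclohexene whose s-cis conformer is strongly disfavoured, and it must bond at its fully substituted terminus. Facial selectivity would rest only on the remote C3 silyl ether. The C5=C6 alkene of A5 must then be hydrogenated to 5α in the presence of the more reactive exocyclic methylene. The chain must be grown from an ester on the neopentyl-type C9, with C13 set separately.
- Comparison: the chosen plan avoids the conflict between two alkenes by introducing C17 only after C5 is set, and takes its absolute configuration from one enzymatic reduction.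

Key step: step 5

Remark on the chemistry: pig liver esterase is taken to hydrolyse the pro-S ester group of 18, giving the R half-ester 19; should the S half-ester form instead, reducing the acid terminus with BH3·SMe2 in place of the ester terminus in step 14 leads to the same lactone 21.

## Steps

Step 1
Reactants: 1 6-methoxy-2-tetralone
Product: 2 6-methoxy-2-tetralone ethylene ketal
Conditions: HOCH2CH2OH, p-TsOH·H2O (cat.), benzene, reflux, Dean–Stark
Reagents that add atoms: ethylene glycol, OCCO
Why: Acid-catalysed ketalisation with azeotropic removal of water; the dioxolane masks the C8 carbonyl against the dissolving metal of step 2 and removes the acidic benzylic C9–H of the β-tetralone.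

Step 2
Reactants: 2 6-methoxy-2-tetralone ethylene ketal
Product: 3 3-methoxy-2,5(10)-diene ketal
Conditions: Li, NH3(l), THF, t-BuOH, −78 → −33 °C; MeOH quench
Reagents that add atoms: none
Why: Birch reduction of an anisole gives the 1-methoxycyclohexa-1,4-diene in which the alkyl-substituted carbons stay unsaturated, i.e. C2=C3(OMe) and the tetrasubstituted C5=C10; the ketal oxygens are homobenzylic and are not cleaved.

Step 3
Reactants: 3 3-methoxy-2,5(10)-diene ketal
Product: 4 5(10)-en-3-one ketal
Conditions: (CO2H)2·2H2O, MeOH/H2O, rt
Reagents that add atoms: water, O
Why: The enol ether is protonated at C2 and hydrolysed much faster than the dioxolane, and the weak acid leaves C5=C10 out of conjugation, as in the standard 19-nor steroid sequence.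

Step 4
Reactants: 4 5(10)-en-3-one ketal
Product: 5 (3S)-5(10)-en-3-ol ketal
Conditions: ketoreductase (S-selective, chosen from a screening panel), NADP+ (cat.), i-PrOH, phosphate buffer pH 7, 30 °C
Reagents that add atoms: none
Why: Enzymatic transfer hydrogenation of a prochiral cyclic ketone; the enzyme pocket must tell the C4 arm (leading directly to the alkene) from the C2 arm and deliver hydride to the face that gives the 3S carbinol, while the neutral medium keeps the β,γ-alkene in place.

Step 5
Reactants: 5 (3S)-5(10)-en-3-ol ketal; 6 diiodomethane
Product: 8 (3S,5S,10S)-5β,10β-methano alcohol ketal, via iodomethylzinc alkoxide 7 (not isolated)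
Conditions: Et2Zn (2.2 equiv), CH2I2 (3 equiv), CH2Cl2, −10 °C → rt; aq. NH4Cl
Reagents that add atoms: none
Why: Et2Zn converts the 3S hydroxyl of 5 into an ethylzinc alkoxide, which exchanges with 6 to give the iodomethylzinc alkoxide 7; its carbenoid carbon is then passed to C5=C10 within the complex through the butterfly-type transition state of the Simmons–Smith reaction, both new bonds (C5–C20 and C10–C20) forming in one concerted, stereospecific [2+1] event while iodide moves to zinc. The closest known reaction type is the hydroxyl-directed zinc-carbenoid cyclopropanation of cyclic homoallylic alcohols, in particular of 3-hydroxy-5(10)-ene decalins of the 19-nor steroid family. The three-membered ring is therefore closed by cheletropic-type addition of a single carbon across an existing ring bond and not by a stepwise cyclisation, so C5 and C10 become stereocentres together and are necessarily cis to the bridging CH2. Both are controlled by the C3 carbinol: zinc is covalently tied to O3, which can reach only the alkene face it shares in the half-chair of ring A, so the 3S (3β) alcohol gives the 5β,10β-methano adduct (5S,10S). The step needs face selectivity and reactivity at a tetrasubstituted alkene; the first is secured by the alkoxide tether, which is far more effective than dative guidance by the dioxolane oxygens (these lie on both faces and are kept from competing by limiting the excess of carbenoid), the second by the electron-rich C5=C10 bond, the only alkene present. The dioxolane should survive if the mixture is kept at or below room temperature and quenched before ZnI2 accumulates as a Lewis acid.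

Step 6
Reactants: 8 (3S,5S,10S)-5β,10β-methano alcohol ketal
Product: 9 5β,10β-methano-3-ketone ketal
Conditions: Dess–Martin periodinane, NaHCO3, CH2Cl2, rt
Reagents that add atoms: none
Why: Buffered periodinane oxidation of the secondary alcohol leaves the acid-sensitive dioxolane and the cyclopropane untouched; the C3 carbinol has served its directing purpose.

Step 7
Reactants: 9 5β,10β-methano-3-ketone ketal
Product: 11 10β-methyl-4-ene-3,8-dione, via cyclopropyl dione 10 (not isolated)
Conditions: conc. HCl, MeOH, reflux
Reagents that add atoms: water, O
Why: Aqueous acid first removes the dioxolane; the resulting dione 10 is C2-symmetric, so enolisation of either carbonyl towards the cyclopropane, protonation at C20 and cleavage of the adjacent ring-fusion–C20 bond give the same 10β-methyl enedione. This is the known acid isomerisation of a β-cyclopropyl ketone to the angular-methyl enone, and the retained C–C20 bond keeps the configuration of the quaternary centre.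

Step 8
Reactants: 11 10β-methyl-4-ene-3,8-dione
Product: 12 10β-methyl-4-en-3-one C8 ketal
Conditions: HOCH2CH2OH, p-TsOH·H2O (cat.), 4 Å MS, CH2Cl2, rt
Reagents that add atoms: ethylene glycol, OCCO
Why: Kinetically selective ketalisation of the saturated, unhindered C8 carbonyl beside the less electrophilic conjugated C3 enone, a standard differentiation in octalindiones.

Step 9
Reactants: 12 10β-methyl-4-en-3-one C8 ketal
Product: 13 4,4,10β-trimethyl-5-en-3-one C8 ketal
Conditions: KOt-Bu, t-BuOH, rt; MeI
Reagents that add atoms: iodomethane, CI
Why: Deconjugative double alkylation: the extended dienolate (deprotonation at C6) is methylated at C4, and a second enolisation and methylation at C4 give the 4,4-dimethyl-5-en-3-one, which cannot re-conjugate; the dioxolane keeps ring B inert.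

Step 10
Reactants: 13 4,4,10β-trimethyl-5-en-3-one C8 ketal
Product: 14 4,4,10β-trimethyl-5α-decalin-3-one C8 ketal
Conditions: H2 (4 atm), 10% Pd/C, EtOAc, rt
Reagents that add atoms: none
Why: Heterogeneous hydrogenation of the trisubstituted C5=C6 alkene from the α face, the β face being shielded by the axial 10β- and 4β-methyl groups; this sets 5α-H and the trans ring fusion.

Step 11
Reactants: 14 4,4,10β-trimethyl-5α-decalin-3-one C8 ketal
Product: 16 3β-hydroxy-4,4,10β-trimethyl-5α-decalin-8-one, via 3β-hydroxy ketal 15 (not isolated)
Conditions: NaBH4, MeOH, 0 °C; then 2 M HCl, THF, rt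
Reagents that add atoms: water, O
Why: Hydride adds axially from the α face of the 4,4-dimethyl-3-ketone (the β face carries the axial 4β- and 10β-methyls), giving the equatorial 3β-alcohol (3S); aqueous acid in the same flask then hydrolyses the dioxolane to release the C8 ketone.

Step 12
Reactants: 16 3β-hydroxy-4,4,10β-trimethyl-5α-decalin-8-one
Product: 17 7-hydroxymethylene-3β-hydroxy-8-ketone
Conditions: NaH, HCO2Et, THF, EtOH (cat.), 0 °C → rt; aq. NaOH, then HCl
Reagents that add atoms: ethyl formate, CCOC=O
Why: Claisen formylation occurs at C7, the α-methylene remote from the quaternary C10 (the usual direction of enolisation of 10-methyl-trans-2-decalones); the hydroxymethylene group takes both C7 hydrogens out of play, and any 3-O-formate is cleaved in the basic work-up.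

Step 13
Reactants: 18 dimethyl 3-methylglutarate
Product: 19 methyl hydrogen (R)-3-methylglutarate
Conditions: pig liver esterase, phosphate buffer pH 7, MeOH (20% v/v), −10 °C, pH-stat with aq. NaOH; then HCl
Reagents that add atoms: water, O
Why: Enzymatic desymmetrisation of a prochiral diester: the esterase hydrolyses one enantiotopic ester group and thereby creates the future C13 stereocentre.

Step 14
Reactants: 19 methyl hydrogen (R)-3-methylglutarate
Product: 21 (S)-4-methyltetrahydro-2H-pyran-2-one, via hydroxy acid 20 (not isolated)
Conditions: LiOH (1 equiv), MeOH, rt, evaporate; LiBH4, THF, 0 °C → reflux; then 2 M HCl, rt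
Reagents that add atoms: none
Why: LiBH4 reduces the methyl ester but not the lithium carboxylate, and acidification lactonises the 5-hydroxy acid to the six-membered lactone. The stereocentre is not touched; its descriptor becomes S only because the priorities of the two arms are exchanged.

Step 15
Reactants: 21 (S)-4-methyltetrahydro-2H-pyran-2-one
Product: 23 methyl (R)-5-iodo-3-methylpentanoate, via silyl ester 22 (not isolated)
Conditions: Me3SiI, CHCl3, 50 °C; then MeOH, rt → 40 °C
Reagents that add atoms: iodotrimethylsilane, C[Si](C)(C)I; methanol, CO
Why: O-Silylation of the lactone carbonyl is followed by SN2 attack of iodide at the primary O–CH2 carbon (lactone dealkylation); methanol then cleaves the silyl ester and the acid released in the flask drives Fischer esterification. The stereocentre is remote from both events.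

Step 16
Reactants: 17 7-hydroxymethylene-3β-hydroxy-8-ketone; 23 methyl (R)-5-iodo-3-methylpentanoate
Product: 26 (13S)-3β-hydroxy-8-oxo-17-norlabdan-15-oic acid, via trilithium trianion 24 (not isolated), via alkylated keto ester 25 (not isolated)
Conditions: LiN(i-Pr)2 (3.2 equiv), THF, −78 → 0 °C; 23, DMPU, −78 → 0 °C; then KOH, MeOH/H2O, reflux; HCl to pH 3
Reagents that add atoms: potassium hydroxide, [K+].[OH-]
Why: Alkylation of a β-keto aldehyde dianion at its more basic terminus: after the hydroxyl and the hydroxymethylene proton, the third equivalent of base can remove only a C9 hydrogen (C7 has none), and this carbanion should displace the primary iodide faster than it attacks the ester. Hot aqueous KOH then removes the formyl group by retro-Claisen cleavage, saponifies the methyl ester (and any ester formed at O3) and equilibrates C9 to the equatorial 9β side chain (9α-H), the configuration that persists in 8-oxo labdanes.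

Step 17
Reactants: 26 (13S)-3β-hydroxy-8-oxo-17-norlabdan-15-oic acid
Product: 27 (13S)-3β-hydroxylabd-8(17)-en-15-oic acid
Conditions: Ph3PCH3Br, KOt-Bu, THF, 0 °C → reflux; HCl work-up
Reagents that add atoms: methyltriphenylphosphonium bromide, C[P+](c1ccccc1)(c1ccccc1)c1ccccc1.[Br-]
Why: Wittig methylenation of the C8 ketone with excess ylide (two equivalents are consumed by the hydroxyl and carboxyl groups), as routinely done on 8-oxo-17-norlabdanes; C9 is already in its thermodynamic configuration, so the basic medium cannot change it.

Step 18
Reactants: 27 (13S)-3β-hydroxylabd-8(17)-en-15-oic acid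
Product: 28 (13S)-3β,7α-dihydroxylabd-8(17)-en-15-oic acid
Conditions: SeO2 (0.5 equiv), t-BuOOH, CH2Cl2, 0 °C → rt
Reagents that add atoms: selenium dioxide, O=[Se]=O; tert-butyl hydroperoxide, CC(C)(C)OO
Why: Allylic hydroxylation by ene reaction and [2,3]-sigmatropic shift: selenium binds C17, the axial 7α-hydrogen of the ring methylene is removed in preference to the tertiary C9–H, and oxygen returns to C7 along the axial α trajectory, opposite the 10β-methyl, restoring the 8(17)-alkene. This is the established outcome for labd-8(17)-enes and related exocyclic methylene decalins.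

Step 19
Reactants: 28 (13S)-3β,7α-dihydroxylabd-8(17)-en-15-oic acid
Product: 29 (13S)-3β,7α-diacetoxylabd-8(17)-en-15-oic acid
Conditions: Ac2O, pyridine, DMAP (cat.), rt; H2O work-up
Reagents that add atoms: acetic anhydride, CC(=O)OC(C)=O
Why: Nucleophile-catalysed acetylation of both secondary hydroxyls (equatorial 3β and axial allylic 7α) under non-acidic conditions; the mixed anhydride formed at C15 is hydrolysed in the aqueous work-up, so the free acid is returned without any ester cleavage.

## Compound list

1 | 6-methoxy-2-tetralone (6-methoxy-3,4-dihydronaphthalen-2(1H)-one; the ketone is C8) | COc1ccc2c(c1)CCC(=O)C2 | starting material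
2 | 6'-methoxy-3',4'-dihydro-1'H-spiro[1,3-dioxolane-2,2'-naphthalene] | COc1ccc2c(c1)CCC3(OCCO3)C2 | intermediate
3 | 6'-methoxy-3',4',5',8'-tetrahydro-1'H-spiro[1,3-dioxolane-2,2'-naphthalene] (3-methoxy-2,5(10)-diene, C8 dioxolane) | COC1=CCC2=C(C1)CCC3(OCCO3)C2 | intermediate
4 | 3',4',5',8'-tetrahydro-1'H-spiro[1,3-dioxolane-2,2'-naphthalen]-6'(7'H)-one (5(10)-en-3-one, C8 dioxolane; achiral) | O=C1CCC2=C(C1)CCC3(OCCO3)C2 | intermediate
5 | (6'S)-3',4',5',6',7',8'-hexahydro-1'H-spiro[1,3-dioxolane-2,2'-naphthalen]-6'-ol (3S alcohol, C5=C10 alkene, C8 dioxolane) | O[C@H]1CCC2=C(C1)CCC3(OCCO3)C2 | intermediate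
6 | diiodomethane | ICI | starting material
7 | iodomethylzinc alkoxide of 5 (not isolated) | IC[Zn]O[C@H]1CCC2=C(C1)CCC3(OCCO3)C2 | intermediate
8 | (3S,5S,10S)-8,8-ethylenedioxy-5β,10β-methanodecalin-3β-ol (cyclopropane carbon C20 bridges C5 and C10 on the face of the 3-hydroxyl) | O[C@H]1CC[C@@]23C[C@]2(C1)CCC4(OCCO4)C3 | intermediate
9 | (5S,10S)-8,8-ethylenedioxy-5β,10β-methanodecalin-3-one | O=C1CC[C@@]23C[C@]2(C1)CCC4(OCCO4)C3 | intermediate
10 | (5S,10S)-5β,10β-methanodecalin-3,8-dione (C2-symmetric; not isolated) | O=C1CC[C@@]23C[C@]2(C1)CCC(=O)C3 | intermediate
11 | (4aR)-4a-methyl-4,4a,7,8-tetrahydronaphthalene-2,6(3H,5H)-dione (10β-methyl-4-ene-3,8-dione) | O=C1CC[C@]2(C)CC(=O)CCC2=C1 | intermediate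
12 | 8,8-ethylenedioxy-10β-methyl-4-en-3-one (C8 dioxolane of 11; 10R) | O=C1CC[C@]2(C)CC3(OCCO3)CCC2=C1 | intermediate
13 | 8,8-ethylenedioxy-4,4,10β-trimethyl-5-en-3-one (10R) | O=C1CC[C@]2(C)CC3(OCCO3)CC=C2C1(C)C | intermediate
14 | 8,8-ethylenedioxy-4,4,10β-trimethyl-5α-decalin-3-one (trans-fused) | O=C1CC[C@]2(C)CC3(OCCO3)CC[C@H]2C1(C)C | intermediate
15 | 8,8-ethylenedioxy-4,4,10β-trimethyl-5α-decalin-3β-ol (not isolated) | O[C@H]1CC[C@]2(C)CC3(OCCO3)CC[C@H]2C1(C)C | intermediate
16 | (4aR,6S,8aR)-6-hydroxy-5,5,8a-trimethyloctahydronaphthalen-2(1H)-one (3β-hydroxy-4,4,10β-trimethyl-5α-decalin-8-one) | O[C@H]1CC[C@]2(C)CC(=O)CC[C@H]2C1(C)C | intermediate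
17 | 7-(hydroxymethylene) derivative of 16 (Z enol of the C7-formyl ketone) | O[C@H]1CC[C@]2(C)CC(=O)/C(=C\O)C[C@H]2C1(C)C | intermediate
18 | dimethyl 3-methylglutarate (dimethyl 3-methylpentanedioate) | COC(=O)CC(C)CC(=O)OC | starting material
19 | (R)-5-methoxy-3-methyl-5-oxopentanoic acid (methyl hydrogen (R)-3-methylglutarate) | COC(=O)C[C@H](C)CC(=O)O | intermediate
20 | (S)-5-hydroxy-3-methylpentanoic acid (formed as its lithium salt; not isolated) | OCC[C@H](C)CC(=O)O | intermediate
21 | (S)-4-methyltetrahydro-2H-pyran-2-one | O=C1C[C@@H](C)CCO1 | intermediate
22 | trimethylsilyl (R)-5-iodo-3-methylpentanoate (not isolated) | ICC[C@H](C)CC(=O)O[Si](C)(C)C | intermediate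
23 | methyl (R)-5-iodo-3-methylpentanoate | ICC[C@H](C)CC(=O)OC | intermediate
24 | trilithium salt of 17 (O3 alkoxide plus dienolate across the formyl carbon, C7, C8 and C9; not isolated) | [Li+].[Li+].[Li+].[O-][C@H]1CC[C@]2(C)C=C([O-])C(=C[O-])C[C@H]2C1(C)C | intermediate
25 | methyl (13S)-3β-hydroxy-7-(hydroxymethylene)-8-oxo-17-norlabdan-15-oate, mixture of C9 epimers (not isolated) | O[C@H]1CC[C@]2(C)C(CC[C@H](C)CC(=O)OC)C(=O)/C(=C\O)C[C@H]2C1(C)C | intermediate
26 | (13S)-3β-hydroxy-8-oxo-17-norlabdan-15-oic acid (5α-H, 9α-H, 10β-methyl) | O[C@H]1CC[C@]2(C)[C@@H](CC[C@H](C)CC(=O)O)C(=O)CC[C@H]2C1(C)C | intermediate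
27 | (13S)-3β-hydroxylabd-8(17)-en-15-oic acid | O[C@H]1CC[C@]2(C)[C@@H](CC[C@H](C)CC(=O)O)C(=C)CC[C@H]2C1(C)C | intermediate
28 | (13S)-3β,7α-dihydroxylabd-8(17)-en-15-oic acid | O[C@H]1CC[C@]2(C)[C@@H](CC[C@H](C)CC(=O)O)C(=C)[C@H](O)C[C@H]2C1(C)C | intermediate
29 | (13S)-3β,7α-diacetoxylabd-8(17)-en-15-oic acid (3S,5R,7R,9R,10S,13S) | C=C1[C@H](OC(C)=O)C[C@H]2C(C)(C)[C@@H](OC(C)=O)CC[C@]2(C)[C@H]1CC[C@H](C)CC(=O)O | target

## Step count and risks

Total step count: 19. Longest linear sequence: 16 steps (steps 1–12 and 16–19); the side-chain branch (steps 13–15) joins at step 16.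

**Step 5 (key step).** Carbenoid transfer to the tetrasubstituted alkene may be slow. A long reaction could let dative coordination by the dioxolane oxygens erode facial control, or let ZnI2 open the dioxolane. Fallback: starting from 5, dibromocarbene (CHBr3, 50% aq. NaOH, BnEt3NCl, CH2Cl2) is used in place of the zinc carbenoid. This far more electrophilic carbene is expected to be guided to the same face by the hydroxyl group at the phase boundary and should give the 20,20-dibromo-5β,10β-methano alcohol F1. Reductive removal of both bromines (n-Bu3SnH, AIBN, toluene, 80 °C) returns to the route at 8.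

**Step 4.** Enantiodiscrimination may be insufficient because the two α-methylene arms of the ketone differ only at their β-carbons, and turnover of a poorly water-soluble ketone may be slow. Fallback: starting from 4, NaBH4 gives the racemic alcohol F2. Esterification with (S)-O-methylmandelic acid (DCC, DMAP) gives two diastereomeric esters, the ester of the 3S alcohol F3 and the ester of the 3R alcohol F4, which are separated by chromatography or crystallisation. Hydrolysis of F3 (LiOH, THF/H2O) returns to the route at 5.

**Step 16.** Substitution at the carbanion beside the quaternary C10 may be slow, which would allow proton transfer from the ester of 23, Claisen attack on it or loss of HI; equilibration at C9 may also be incomplete. Fallback: starting from 17 and 23, the C9–C11 bond is made by carbonyl addition in place of substitution. Kornblum oxidation of 23 (DMSO, NaHCO3, heat) gives methyl (S)-3-methyl-5-oxopentanoate F5. Addition of the trianion 24 to F5 gives the C11-hydroxy adduct F6. KOH in MeOH/H2O at reflux (deformylation, dehydration, saponification) gives the 9(11)-en-8-one acid F7. Hydrogenation of the conjugated alkene (H2, Pd/C, EtOAc) from the α face returns to the route at 26.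

**Step 18.** Over-oxidation of the allylic alcohol to the enone, competing attack at the tertiary C9–H and loss of axial selectivity are all possible. Fallback: starting from 26, oxygen is placed on C7 before the alkene exists. LiN(i-Pr)2 with Me3SiCl present (THF, −78 °C) gives the kinetic Δ7 silyl enol ether F8, also silylated at O3 and at the carboxyl group. Rubottom oxidation (mCPBA, NaHCO3, CH2Cl2; dilute acid work-up) should deliver oxygen anti to the 10β-methyl and give the 7α-hydroxy-8-oxo acid F9. Wittig methylenation with excess Ph3P=CH2, in which the C7 alkoxide protects C7–H from enolisation, returns to the route at 28.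

**Step 10.** Reduction of an alkene flanked by a quaternary carbon on each side may be sluggish, and partial β-face addition would give the cis-fused isomer. Fallback: starting from 12 (step 9 is bypassed), the ring fusion is set by dissolving-metal protonation in place of surface hydrogenation. Thiophenol, aqueous formaldehyde and Et3N give the 4-(phenylthiomethyl) enone F10; desulfurisation with Raney Ni gives the 4-methyl enone F11. Reduction with Li in NH3/THF (protonation at C5 to the trans-fused enolate) and trapping of the C4 enolate with MeI returns to the route at 14.

## Further compounds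

F1 | step 5 | (3S,5S,10S)-20,20-dibromo-8,8-ethylenedioxy-5β,10β-methanodecalin-3β-ol | O[C@H]1CC[C@@]23C(Br)(Br)[C@]2(C1)CCC4(OCCO4)C3
F2 | step 4 | racemic 5(10)-en-3-ol C8 dioxolane | OC1CCC2=C(C1)CCC3(OCCO3)C2
F3 | step 4 | (S)-O-methylmandelate of the 3S alcohol 5 | CO[C@H](C(=O)O[C@H]1CCC2=C(C1)CCC3(OCCO3)C2)c1ccccc1
F4 | step 4 | (S)-O-methylmandelate of the 3R alcohol | CO[C@H](C(=O)O[C@@H]1CCC2=C(C1)CCC3(OCCO3)C2)c1ccccc1
F5 | step 16 | methyl (S)-3-methyl-5-oxopentanoate | O=CC[C@H](C)CC(=O)OC
F6 | step 16 | methyl (13S)-3β,11-dihydroxy-7-(hydroxymethylene)-8-oxo-17-norlabdan-15-oate (C9 and C11 epimers) | O[C@H]1CC[C@]2(C)C(C(O)C[C@H](C)CC(=O)OC)C(=O)/C(=C\O)C[C@H]2C1(C)C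
F7 | step 16 | (13S)-3β-hydroxy-8-oxo-17-norlabd-9(11)-en-15-oic acid | O[C@H]1CC[C@]2(C)C(=CC[C@H](C)CC(=O)O)C(=O)CC[C@H]2C1(C)C
F8 | step 18 | trimethylsilyl (13S)-3β,8-bis(trimethylsilyloxy)-17-norlabd-7-en-15-oate | C[Si](C)(C)O[C@H]1CC[C@]2(C)[C@@H](CC[C@H](C)CC(=O)O[Si](C)(C)C)C(O[Si](C)(C)C)=CC[C@H]2C1(C)C
F9 | step 18 | (13S)-3β,7α-dihydroxy-8-oxo-17-norlabdan-15-oic acid | O[C@H]1CC[C@]2(C)[C@@H](CC[C@H](C)CC(=O)O)C(=O)[C@H](O)C[C@H]2C1(C)C
F10 | step 10 | 8,8-ethylenedioxy-10β-methyl-4-(phenylthiomethyl)-4-en-3-one | O=C1CC[C@]2(C)CC3(OCCO3)CCC2=C1CSc1ccccc1
F11 | step 10 | 8,8-ethylenedioxy-4,10β-dimethyl-4-en-3-one | O=C1CC[C@]2(C)CC3(OCCO3)CCC2=C1C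
A1 | alternative 1 | bicyclic 6,8-dibromo-5,8-dien-7-one with quaternary C10, silyl ethers at O3 and O15 | O=C1C(Br)=C(CC[C@H](C)CCO[Si](C)(C)C(C)(C)C)[C@@]2(C)CC[C@H](O[Si](C)(C)C(C)(C)C)C(C)(C)C2=C1Br
A2 | alternative 1 | 2,6-dibromo-4-methylphenol carrying the C11–C15 chain at C9 and the C4–C1 mesylate tether at C5 | Oc1c(Br)c(CC[C@H](C)CCO[Si](C)(C)C(C)(C)C)c(C)c(C(C)(C)[C@@H](O[Si](C)(C)C(C)(C)C)CCOS(C)(=O)=O)c1Br
A3 | alternative 2 | trans-fused bicyclic aldehyde (C11 formyl, C8 triethylsilyl ether, C6=C7, C3 tert-butyldimethylsilyl ether) | CC[Si](CC)(CC)O[C@H]1C=C[C@H]2C(C)(C)[C@@H](O[Si](C)(C)C(C)(C)C)CC[C@]2(C)[C@H]1C=O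
A4 | alternative 2 | open-chain triene: (E)-3-methyl enal tethered to an (E,E)-1-triethylsilyloxy diene, 3S silyl ether | O=C/C=C(\C)CC[C@H](O[Si](C)(C)C(C)(C)C)C(C)(C)/C=C/C=C/O[Si](CC)(CC)CC
A5 | alternative 3 | bicyclic 5,8(17)-diene C11 ethyl ester with C3 silyl ether | C=C1CC=C2C(C)(C)[C@@H](O[Si](C)(C)C(C)(C)C)CC[C@]2(C)[C@H]1C(=O)OCC
A6 | alternative 3 | (S)-tert-butyldimethylsilyl ether of 2,2,4-trimethyl-3-vinylcyclohex-3-en-1-ol | C=CC1=C(C)CC[C@H](O[Si](C)(C)C(C)(C)C)C1(C)C
A7 | alternative 3 | ethyl buta-2,3-dienoate | C=C=CC(=O)OCC
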